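Readings and results were generated by integration with made-up constants; scatter was added.

A share of bis adduct read at a single time looks like a property of the temperature, but it is a position on a clock, and the trap is to forget the clock. Two times matter: the time of reading, and the crossover time, when triple product catches up with bis adduct. Their ratio places each flask.

| setting | delta | eta | south-west | east | north-west |
|---|---|---|---|---|---|
| starting material | 0.025 M | 0.038 M | 0.050 M | 0.050 M | 0.050 M |
| partner | 1.5 equiv | 1.5 equiv | 1.50 equiv | 1.50 equiv | 1.50 equiv |
| temperature | 100 °C | 122 °C | 130 °C | 90 °C | 110 °C |
| remark | run made earlier | run made earlier |  |  |  |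
| time |  |  | 50 min | 50 min | 50 min |

| run | time / min | bis adduct / % | triple product / % |
|---|---|---|---|
| delta | 12.0 | 2 | 0 |
| delta | 20.0 | 1 | 0 |
| delta | 40.0 | 4 | 3 |
| delta | 50.0 | 4 | 2 |
| delta | 60.0 | 4 | 5 |
| delta | 120 | 9 | 8 |
| delta | 180 | 10 | 14 |
| eta | 3.00 | 4 | 0 |
| eta | 5.00 | 0 | 0 |
| eta | 8.00 | 4 | 1 |
| eta | 12.0 | 6 | 1 |
| eta | 15.0 | 5 | 3 |
| eta | 25.0 | 8 | 9 |
| eta | 40.0 | 9 | 16 |

(readings scatter by 1.5 percentage points)

- the flask that comes out highest in share of bis adduct in all that became bis adduct or triple product or tetra adduct, or "all alike" when all lie within 1.5 percentage points (south-west / east / north-west / all alike)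
- share of bis adduct in all that became bis adduct or triple product or tetra adduct, south-west
- share of bis adduct in all that became bis adduct or triple product or tetra adduct, east
- share of bis adduct in all that became bis adduct or triple product or tetra adduct, north-west

In the delta run the crossover comes near 120 min (9% bis adduct, 8% triple product), and in the eta run near 25.0 min (8% against 9%). Bis adduct is then about half of the pair, to within a scatter of 1.5 percentage points. But the eta run is both hotter and more concentrated, so I assume the steps go with partner concentration and multiply it by the time. This gives a crossover dose of 4.50 M·min at 100 °C and 1.42 M·min at 122 °C, a drop of 0.501 powers of ten.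

Carried along that logarithmic line, outside the two runs, the crossover dose at 90 °C is 7.59 M·min. With the partner charged here, the crossover times are 101 min for east, 35.6 min for north-west and 12.5 min for south-west. Against 50 min, the logarithms of reading time over crossover time are −0.305, 0.148 and 0.602. So I expect east to be read before its crossover, north-west just after and south-west well after.

The forecast names east, with 82% there, 50% north-west and 15% south-west, on the ground that “bis share falls steeply with conversion”.

The flasks give 68.3% for east, 37.4% for north-west and 21.0% for south-west, highest in east, each on the side of the crossover my two times put it.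

    starting material + partner → single product + by-product (k = 0.142 /M/min, Ea = 58.0 kJ/mol)
    partner + single product → bis adduct + by-product (k = 0.112 /M/min, Ea = 92.0 kJ/mol)
    partner + bis adduct → triple product + by-product (k = 0.358 /M/min, Ea = 67.0 kJ/mol)
    partner + triple product → tetra adduct + by-product (k = 0.0429 /M/min, Ea = 66.0 kJ/mol)
    starting material ⇌ dormant form (K = 1.28, k = 0.00667 /min, Ea = 110 kJ/mol, ΔH = −8.00 kJ/mol)
    (constants at 90 °C)

East stands high mainly because of the hour of its reading: at 50 min, before my estimated 101 min crossover, it gives 68.3%, and at 500 min, ten times as late, it gives 22.9%. Now take east with 3.80 equiv of partner. The same dose 7.59 M·min gives a crossover at 39.9 min, earlier than the reading, so bis adduct should trail. The computed share is 39.5%, with 9.89% bis adduct against 13.6% triple product.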